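**Retrosynthetic overview**

1. Target 20 comes from hydrogenolysis of the six benzyl ethers of 19, and 19 from hydrogenation of the C3=C4 bond of 2H-chromene 18 on the face anti to the C2 aryl group, which sets C3 cis to C2.
2. The strategy rests on the C3–C4 bond of the pyran ring: C3 carries the ester oxygen and C4 is the benzylic CH2 on the A ring, so this bond is made as the C3=C4 double bond of a 3-aroyloxy-2H-chromene by ring-closing metathesis between the A-ring ortho-vinyl group and a 1-aroyloxyvinyl group (17 → 18), with C2 carried through unchanged.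
3. Enol ester 17 comes from Markovnikov addition of 4-(benzyloxy)benzoic acid to terminal alkyne 15. A ruthenium/carbonate catalyst is used rather than cationic gold, which would be expected to close the alkyne onto the free ortho C–H of the electron-rich A ring.
4. Alkyne 15 comes from Mitsunobu inversion of propargylic alcohol 10 with vinylphenol 13; 10 from Alpine-Borane reduction of the gallate-derived ynone 7; 13 from 2,4,6-trihydroxybenzaldehyde by dibenzylation and Wittig methylenation.
5. Ring order: the A and B rings are bought; the pyran ring is the only ring formed (step 10).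

Key step: step 10

Remark: the descriptor at the future C2 alternates (9 S, 10 R, 15 S, 17 and 18 R) through changes in CIP priority alone; the only change of geometry at this carbon is the inversion in step 8.

**Route**

Step 1
Reactants: 1 methyl gallate
Product: 2 methyl 3,4,5-tris(benzyloxy)benzoate
Conditions: BnBr (3.3 equiv), K2CO3, DMF, 60 °C
Reagents that add atoms: benzyl bromide BrCc1ccccc1
Why: Williamson etherification in which carbonate deprotonates the three phenols and the phenolates displace bromide from benzyl bromide (SN2), the methyl ester being inert to K2CO3 in dry DMF.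

Step 2
Reactants: 2 methyl 3,4,5-tris(benzyloxy)benzoate
Product: 3 N-methoxy-N-methyl-3,4,5-tris(benzyloxy)benzamide
Conditions: MeNH(OMe)·HCl, i-PrMgCl, THF, −20 to 0 °C
Reagents that add atoms: N,O-dimethylhydroxylamine hydrochloride CNOC.Cl
Why: Weinreb amide formation from an ester, in which the chloromagnesium amide made from the hydroxylamine salt and i-PrMgCl adds to the unhindered benzoate and expels methoxide, and the product amide does not react further with the magnesium amide.

Step 3
Reactants: 3 N-methoxy-N-methyl-3,4,5-tris(benzyloxy)benzamide; 4 ethynyltrimethylsilane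
Product: 7 1-[3,4,5-tris(benzyloxy)phenyl]-3-(trimethylsilyl)prop-2-yn-1-one, via lithium (trimethylsilyl)acetylide 5 (not isolated), via lithium hemiaminal adduct 6 (not isolated)
Conditions: 4, n-BuLi, THF, −78 °C; then 3, −78 to 0 °C; cold aq NH4Cl
Reagents that add atoms: none
Why: Weinreb ketone synthesis, in which acetylide 5 adds once to give the lithium-chelated tetrahedral adduct 6 that collapses to the ynone only on protonation, so no tertiary alcohol forms, and the cold quench keeps the released hydroxylamine from adding to the ynone.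

Step 4
Reactants: 7 1-[3,4,5-tris(benzyloxy)phenyl]-3-(trimethylsilyl)prop-2-yn-1-one
Product: 9 (1S)-1-[3,4,5-tris(benzyloxy)phenyl]-3-(trimethylsilyl)prop-2-yn-1-ol, via B-alkoxy-9-BBN borinate 8 (not isolated)
Conditions: (S)-Alpine-Borane (2 equiv), neat, rt; then MeCHO; then HOCH2CH2NH2, Et2O, 0 °C
Reagents that add atoms: none
Why: Midland reduction, in which the pinanyl C–H hydride is transferred through a boat-like six-membered transition state with the slim alkynyl group next to the pinane methyl group and the aryl group pointing away, so the reagent from (−)-α-pinene should give the (S)-carbinol (the same sense as the known reduction of 1-octyn-3-one to its R alcohol by the R reagent); the benzyl ethers and the C–Si bond are inert, and ethanolamine frees the alcohol from borinate 8 without base-induced desilylation.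

Step 5
Reactants: 9 (1S)-1-[3,4,5-tris(benzyloxy)phenyl]-3-(trimethylsilyl)prop-2-yn-1-ol
Product: 10 (1R)-1-[3,4,5-tris(benzyloxy)phenyl]prop-2-yn-1-ol
Conditions: K2CO3 (cat.), MeOH/THF, 0 °C to rt
Reagents that add atoms: none
Why: Base-catalysed protodesilylation (methoxide attacks silicon, the acetylide is protonated by methanol) that does not involve the carbinol centre, whose descriptor becomes R only because ethynyl ranks below aryl whereas silylethynyl ranks above it.

Step 6
Reactants: 11 2,4,6-trihydroxybenzaldehyde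
Product: 12 2,4-bis(benzyloxy)-6-hydroxybenzaldehyde
Conditions: BnBr (2.05 equiv), K2CO3 (2.2 equiv), DMF, 0 °C to rt
Reagents that add atoms: benzyl bromide BrCc1ccccc1
Why: Regioselective Williamson etherification, in which the 4-OH and one 2-OH are alkylated and the remaining ortho OH, locked in a hydrogen bond to the formyl group, is the least nucleophilic, so two equivalents of benzyl bromide should stop at the dibenzyl ether.

Step 7
Reactants: 12 2,4-bis(benzyloxy)-6-hydroxybenzaldehyde
Product: 13 3,5-bis(benzyloxy)-2-ethenylphenol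
Conditions: Ph3PCH3Br (2.5 equiv), KOt-Bu (2.4 equiv), THF, 0 °C to rt; aq NH4Cl
Reagents that add atoms: methyltriphenylphosphonium bromide C[P+](c1ccccc1)(c1ccccc1)c1ccccc1.[Br-]
Why: Wittig methylenation, in which the acidic phenol consumes one equivalent of ylide and the excess converts the formyl group into the vinyl group through the oxaphosphetane; the acid-sensitive electron-rich vinylphenol is released by a mild work-up and used without storage.

Step 8
Reactants: 10 (1R)-1-[3,4,5-tris(benzyloxy)phenyl]prop-2-yn-1-ol; 13 3,5-bis(benzyloxy)-2-ethenylphenol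
Product: 15 1,5-bis(benzyloxy)-2-ethenyl-3-{[(1S)-1-[3,4,5-tris(benzyloxy)phenyl]prop-2-yn-1-yl]oxy}benzene, via alkoxyphosphonium phenolate 14 (not isolated)
Conditions: PPh3, DIAD, toluene, 0 °C to rt
Reagents that add atoms: none
Why: Mitsunobu etherification, in which the phenol (pKa about 10) protonates the PPh3–DIAD betaine and its phenolate displaces triphenylphosphine oxide from alkoxyphosphonium ion 14 by SN2 with inversion, turning the (R)-carbinol into the (S)-ether; toluene and low temperature disfavour ionisation of the benzylic–propargylic centre, whose 3,4,5-trialkoxyphenyl group is only a weak cation stabiliser because the 4-alkoxy group is twisted out of conjugation.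

Step 9
Reactants: 15 1,5-bis(benzyloxy)-2-ethenyl-3-{[(1S)-1-[3,4,5-tris(benzyloxy)phenyl]prop-2-yn-1-yl]oxy}benzene; 16 4-(benzyloxy)benzoic acid
Product: 17 (3R)-3-[3,5-bis(benzyloxy)-2-ethenylphenoxy]-3-[3,4,5-tris(benzyloxy)phenyl]prop-1-en-2-yl 4-(benzyloxy)benzoate
Conditions: [RuCl2(p-cymene)]2 (2.5 mol %), P(2-furyl)3 (5 mol %), Na2CO3 (10 mol %), toluene, 60 °C
Reagents that add atoms: none
Why: Ruthenium(II)-catalysed Markovnikov hydro-acyloxylation of a terminal alkyne (carboxylate attack at the internal carbon of the Ru-bound alkyne, then protodemetalation), the regiochemistry known for the tri(2-furyl)phosphine/carbonate catalyst system and for propargylic oxygen-substituted alkynes; the weakly basic, non-Lewis-acidic medium should leave the propargylic stereocentre, the styrene and the free ortho C–H of the A ring untouched, and the descriptor changes to R only through the change in priorities.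

Step 10
Reactants: 17 (3R)-3-[3,5-bis(benzyloxy)-2-ethenylphenoxy]-3-[3,4,5-tris(benzyloxy)phenyl]prop-1-en-2-yl 4-(benzyloxy)benzoate
Product: 18 (2R)-5,7-bis(benzyloxy)-2-[3,4,5-tris(benzyloxy)phenyl]-2H-chromen-3-yl 4-(benzyloxy)benzoate
Conditions: Hoveyda–Grubbs II (10 mol %), 1,4-benzoquinone (20 mol %), toluene (5 mM), 80 °C, Ar sparge
Reagents that add atoms: none
Why: Ring-closing olefin metathesis: the ruthenium alkylidene first exchanges with the monosubstituted A-ring vinyl group, the resulting ruthenium benzylidene adds intramolecularly across the CH2=C(OCOAr) unit to a ruthenacyclobutane, and cycloreversion releases the C3=C4 enol ester with Ru=CH2, ethylene leaving the solution. The closest known reactions are ring-closing metathesis of enol esters, silyl enol ethers and enol ethers onto styrenes, and the closure of 2-vinylphenyl allyl ethers to 2H-chromenes. The pyran ring closes as a six-membered ring with the new double bond endocyclic between C3 and C4, the atoms O1, C2 and C3 coming from the side chain and C4, C4a and C8a from the styrene. No stereocentre is formed; C2 lies outside the metallacycle and under neutral conditions its benzylic, allylic C–O bond is not ionised, so the R configuration is carried through. The step needs loading at the styrene rather than at the enol ester and release of the product without double-bond migration: the 1,1-disubstituted, acyloxy-bearing alkene is too hindered to load first (it would give a Fischer-type carbene), the phosphine-free second-generation catalyst at 80 °C reopens the ortho-oxygen chelate of the benzylidene, benzoquinone removes Ru–H species, and high dilution with ethylene removal suppresses intermolecular dimerisation of the styrene.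

Step 11
Reactants: 18 (2R)-5,7-bis(benzyloxy)-2-[3,4,5-tris(benzyloxy)phenyl]-2H-chromen-3-yl 4-(benzyloxy)benzoate
Product: 19 (2R,3R)-5,7-bis(benzyloxy)-2-[3,4,5-tris(benzyloxy)phenyl]-3,4-dihydro-2H-chromen-3-yl 4-(benzyloxy)benzoate
Conditions: H2 (20 bar), [Rh(cod)(dppb)]BF4 (5 mol %), CH2Cl2, rt
Reagents that add atoms: none
Why: Chelation-assisted homogeneous hydrogenation of an enol ester (cationic Rh–diphosphine, Schrock–Osborn type), in which both hydrogens add syn to the C3=C4 face anti to the C2 aryl group, held pseudoaxial by allylic (A1,2) strain with the C3 ester, so that H at C3 ends trans and the ester cis to the aryl group (3R); benzyl ethers, the aryl ester and the benzylic C2–O bond are not hydrogenolysed by rhodium under these conditions.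

Step 12
Reactants: 19 (2R,3R)-5,7-bis(benzyloxy)-2-[3,4,5-tris(benzyloxy)phenyl]-3,4-dihydro-2H-chromen-3-yl 4-(benzyloxy)benzoate
Product: 20 epigallocatechin 3-O-(4-hydroxybenzoate), (2R,3R)-5,7-dihydroxy-2-(3,4,5-trihydroxyphenyl)-3,4-dihydro-2H-chromen-3-yl 4-hydroxybenzoate
Conditions: H2 (1 atm), 20% Pd(OH)2/C, THF/MeOH, rt
Reagents that add atoms: none
Why: Hydrogenolysis of the six benzyl aryl ethers over Pearlman's catalyst in neutral medium, as practised for benzylated flavan-3-ol esters, which leaves the secondary benzoate, the chroman C2–O bond and both stereocentres untouched and involves no base that could cause acyl migration or C2 epimerisation.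

**Compound list**

1 | methyl gallate | COC(=O)c1cc(O)c(O)c(O)c1 | starting material
2 | methyl 3,4,5-tris(benzyloxy)benzoate | COC(=O)c1cc(OCc2ccccc2)c(OCc2ccccc2)c(OCc2ccccc2)c1 | intermediate
3 | N-methoxy-N-methyl-3,4,5-tris(benzyloxy)benzamide | CON(C)C(=O)c1cc(OCc2ccccc2)c(OCc2ccccc2)c(OCc2ccccc2)c1 | intermediate
4 | ethynyltrimethylsilane | C#C[Si](C)(C)C | starting material
5 | lithium (trimethylsilyl)acetylide | [Li]C#C[Si](C)(C)C | intermediate (not isolated)
6 | lithium 1-[methoxy(methyl)amino]-1-[3,4,5-tris(benzyloxy)phenyl]-3-(trimethylsilyl)prop-2-yn-1-olate (tetrahedral adduct, racemic) | CON(C)C(O[Li])(C#C[Si](C)(C)C)c1cc(OCc2ccccc2)c(OCc2ccccc2)c(OCc2ccccc2)c1 | intermediate (not isolated)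
7 | 1-[3,4,5-tris(benzyloxy)phenyl]-3-(trimethylsilyl)prop-2-yn-1-one | C[Si](C)(C)C#CC(=O)c1cc(OCc2ccccc2)c(OCc2ccccc2)c(OCc2ccccc2)c1 | intermediate
8 | 9-{[(1S)-1-[3,4,5-tris(benzyloxy)phenyl]-3-(trimethylsilyl)prop-2-yn-1-yl]oxy}-9-borabicyclo[3.3.1]nonane | C[Si](C)(C)C#C[C@@H](OB1C2CCCC1CCC2)c1cc(OCc2ccccc2)c(OCc2ccccc2)c(OCc2ccccc2)c1 | intermediate (not isolated)
9 | (1S)-1-[3,4,5-tris(benzyloxy)phenyl]-3-(trimethylsilyl)prop-2-yn-1-ol | C[Si](C)(C)C#C[C@@H](O)c1cc(OCc2ccccc2)c(OCc2ccccc2)c(OCc2ccccc2)c1 | intermediate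
10 | (1R)-1-[3,4,5-tris(benzyloxy)phenyl]prop-2-yn-1-ol | C#C[C@@H](O)c1cc(OCc2ccccc2)c(OCc2ccccc2)c(OCc2ccccc2)c1 | intermediate
11 | 2,4,6-trihydroxybenzaldehyde | O=Cc1c(O)cc(O)cc1O | starting material
12 | 2,4-bis(benzyloxy)-6-hydroxybenzaldehyde | O=Cc1c(O)cc(OCc2ccccc2)cc1OCc1ccccc1 | intermediate
13 | 3,5-bis(benzyloxy)-2-ethenylphenol | C=Cc1c(O)cc(OCc2ccccc2)cc1OCc1ccccc1 | intermediate
14 | {[(1R)-1-[3,4,5-tris(benzyloxy)phenyl]prop-2-yn-1-yl]oxy}triphenylphosphonium 3,5-bis(benzyloxy)-2-ethenylphenolate | C#C[C@@H](O[P+](c1ccccc1)(c1ccccc1)c1ccccc1)c1cc(OCc2ccccc2)c(OCc2ccccc2)c(OCc2ccccc2)c1.[O-]c1cc(OCc2ccccc2)cc(OCc2ccccc2)c1C=C | intermediate (not isolated)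
15 | 1,5-bis(benzyloxy)-2-ethenyl-3-{[(1S)-1-[3,4,5-tris(benzyloxy)phenyl]prop-2-yn-1-yl]oxy}benzene | C#C[C@H](Oc1cc(OCc2ccccc2)cc(OCc2ccccc2)c1C=C)c1cc(OCc2ccccc2)c(OCc2ccccc2)c(OCc2ccccc2)c1 | intermediate
16 | 4-(benzyloxy)benzoic acid | O=C(O)c1ccc(OCc2ccccc2)cc1 | starting material
17 | (3R)-3-[3,5-bis(benzyloxy)-2-ethenylphenoxy]-3-[3,4,5-tris(benzyloxy)phenyl]prop-1-en-2-yl 4-(benzyloxy)benzoate | C=Cc1c(OCc2ccccc2)cc(OCc2ccccc2)cc1O[C@@H](C(=C)OC(=O)c1ccc(OCc2ccccc2)cc1)c1cc(OCc2ccccc2)c(OCc2ccccc2)c(OCc2ccccc2)c1 | intermediate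
18 | (2R)-5,7-bis(benzyloxy)-2-[3,4,5-tris(benzyloxy)phenyl]-2H-chromen-3-yl 4-(benzyloxy)benzoate | O=C(OC1=Cc2c(OCc3ccccc3)cc(OCc3ccccc3)cc2O[C@@H]1c1cc(OCc2ccccc2)c(OCc2ccccc2)c(OCc2ccccc2)c1)c1ccc(OCc2ccccc2)cc1 | intermediate
19 | (2R,3R)-5,7-bis(benzyloxy)-2-[3,4,5-tris(benzyloxy)phenyl]-3,4-dihydro-2H-chromen-3-yl 4-(benzyloxy)benzoate | O=C(O[C@@H]1Cc2c(OCc3ccccc3)cc(OCc3ccccc3)cc2O[C@@H]1c1cc(OCc2ccccc2)c(OCc2ccccc2)c(OCc2ccccc2)c1)c1ccc(OCc2ccccc2)cc1 | intermediate
20 | epigallocatechin 3-O-(4-hydroxybenzoate), (2R,3R) | O=C(O[C@@H]1Cc2c(O)cc(O)cc2O[C@@H]1c1cc(O)c(O)c(O)c1)c1ccc(O)cc1 | target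

**Step count and risks**

Total step count: 12. Longest linear sequence: 10 (steps 1–5, then 8–12).

Steps most likely to fail:

Step 10 (key step). The catalyst may be held as an oxygen-chelated benzylidene at the doubly ortho-oxygenated styrene and fail to turn over onto the hindered acyloxy-substituted alkene, or ruthenium hydride from catalyst decay may move the double bonds before closure. The fallback sets out from 15 and returns to the route at 19; it closes the ring between two monosubstituted alkenes and introduces the C3 oxygen afterwards. Lindlar semihydrogenation (H2, Pd/CaCO3–Pb, quinoline, EtOAc) should give the allyl aryl ether F1. Ring-closing metathesis (Grubbs II, CH2Cl2, 40 °C) should give the flav-3-ene F2. Hydroboration–oxidation (BH3·THF; NaOH, H2O2) adds anti to the C2 aryl group and should give the 2,3-trans flavan-3-ol F3. Dess–Martin oxidation should give the flavan-3-one F4, and L-Selectride (THF, −78 °C) delivers hydride anti to the aryl group to the 2,3-cis flavan-3-ol F5. Esterification with acid 16 (EDC, DMAP, CH2Cl2) then gives 19.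

Step 9. The acid may add with anti-Markovnikov regiochemistry through a ruthenium vinylidene, or addition at the hindered internal carbon may be so slow that metal-induced cyclisation of the alkyne onto the A ring or the styrene takes over. The fallback sets out from 15 and returns at 17; it replaces the direct addition by a boron-mediated C–O coupling. α-Selective copper-catalysed protoboration (B2pin2, MeOH, N-aryl NHC–CuCl, NaOt-Bu, THF) should give the internal alkenylboronate F6. KHF2 (MeOH/H2O) converts it into the potassium alkenyltrifluoroborate F7. Copper-catalysed oxidative coupling with acid 16 (CuBr, DMAP, molecular sieves, O2, MeCN, 60 °C) should then give enol ester 17.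

Step 11. The cationic rhodium may be sequestered by the electron-rich arenes so that turnover stops, hydride addition and elimination may move the double bond into the C2–C3 position with loss of the C2 configuration, or facial discrimination may be incomplete. The fallback sets out from 18 and returns at 19; it sets C3 by hydride reduction of a ketone instead of alkene hydrogenation. Methyllithium (2.2 equiv, THF, −78 °C) cleaves the enol ester regiospecifically to the lithium enolate F8. Cold protonation (AcOH, −78 °C) gives the flavan-3-one F4 without exposing C2 to base at higher temperature. L-Selectride then gives the cis flavan-3-ol F5, and esterification with 16 (EDC, DMAP) gives 19.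

**Further compounds**

F1 | step 10 | 1,5-bis(benzyloxy)-2-ethenyl-3-{[(1S)-1-[3,4,5-tris(benzyloxy)phenyl]prop-2-en-1-yl]oxy}benzene | C=C[C@H](Oc1cc(OCc2ccccc2)cc(OCc2ccccc2)c1C=C)c1cc(OCc2ccccc2)c(OCc2ccccc2)c(OCc2ccccc2)c1
F2 | step 10 | (2S)-5,7-bis(benzyloxy)-2-[3,4,5-tris(benzyloxy)phenyl]-2H-chromene | C1=Cc2c(OCc3ccccc3)cc(OCc3ccccc3)cc2O[C@@H]1c1cc(OCc2ccccc2)c(OCc2ccccc2)c(OCc2ccccc2)c1
F3 | step 10 | (2R,3S)-5,7-bis(benzyloxy)-2-[3,4,5-tris(benzyloxy)phenyl]-3,4-dihydro-2H-chromen-3-ol (2,3-trans) | O[C@H]1Cc2c(OCc3ccccc3)cc(OCc3ccccc3)cc2O[C@@H]1c1cc(OCc2ccccc2)c(OCc2ccccc2)c(OCc2ccccc2)c1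
F4 | step 10 | (2R)-5,7-bis(benzyloxy)-2-[3,4,5-tris(benzyloxy)phenyl]-2H-chromen-3(4H)-one | O=C1Cc2c(OCc3ccccc3)cc(OCc3ccccc3)cc2O[C@@H]1c1cc(OCc2ccccc2)c(OCc2ccccc2)c(OCc2ccccc2)c1
F5 | step 10 | (2R,3R)-5,7-bis(benzyloxy)-2-[3,4,5-tris(benzyloxy)phenyl]-3,4-dihydro-2H-chromen-3-ol (2,3-cis) | O[C@@H]1Cc2c(OCc3ccccc3)cc(OCc3ccccc3)cc2O[C@@H]1c1cc(OCc2ccccc2)c(OCc2ccccc2)c(OCc2ccccc2)c1
F6 | step 9 | 2-{(3S)-3-[3,5-bis(benzyloxy)-2-ethenylphenoxy]-3-[3,4,5-tris(benzyloxy)phenyl]prop-1-en-2-yl}-4,4,5,5-tetramethyl-1,3,2-dioxaborolane | C=C(B1OC(C)(C)C(C)(C)O1)[C@H](Oc1cc(OCc2ccccc2)cc(OCc2ccccc2)c1C=C)c1cc(OCc2ccccc2)c(OCc2ccccc2)c(OCc2ccccc2)c1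
F7 | step 9 | potassium {(3S)-3-[3,5-bis(benzyloxy)-2-ethenylphenoxy]-3-[3,4,5-tris(benzyloxy)phenyl]prop-1-en-2-yl}trifluoroborate | C=C([B-](F)(F)F)[C@H](Oc1cc(OCc2ccccc2)cc(OCc2ccccc2)c1C=C)c1cc(OCc2ccccc2)c(OCc2ccccc2)c(OCc2ccccc2)c1.[K+]
F8 | step 11 | lithium (2R)-5,7-bis(benzyloxy)-2-[3,4,5-tris(benzyloxy)phenyl]-2H-chromen-3-olate | [Li]OC1=Cc2c(OCc3ccccc3)cc(OCc3ccccc3)cc2O[C@@H]1c1cc(OCc2ccccc2)c(OCc2ccccc2)c(OCc2ccccc2)c1
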